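## Retrosynthetic overview

- **Late bonds.** The C11 carbinol comes from a C7 methyl ester (2 MeMgBr). The C4–O aryl ether comes from Markovnikov capture of the tertiary C4 cation of a 4(15)-exocyclic alkene by the 2-OH of intact honokiol, which sets C4.
- **Alkene and nitro group.** The exocyclic alkene comes from the C4 ketone (Wittig). The nitro group that activated C9 is removed beforehand by radical denitration.
- **Key disconnection (ring B: C10–C9, C9–C8, C5–C6).** Nitromethane is a reversed-polarity (d1, acyl-anion-type) one-carbon linchpin. Its N-bearing carbon is bonded as a donor to two acceptor β-carbons: the enone β-carbon C10 (catalytic asymmetric, quaternary centre) and the β-carbon of methyl 2-(bromomethyl)acrylate. The ketone enolate then closes C5–C6 by Michael addition.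
- **Ring order.** Ring A is bought (3-methylcyclohex-2-enone), ring B is made by the [3+3] annulation, and both aryl rings arrive together as honokiol. C5 and C7 are set by equilibration relative to C10.

Assumption: C1–C15 are eudesmane locants (C4 ether carbon, C10 angular-methyl carbon, C7 side-chain carbon); the cinchona amine pseudoenantiomer that delivers the (S)-nitro ketone is used (quinine-derived shown).

## Route

Step 1
Reactants: 1 3-methylcyclohex-2-en-1-one; 2 nitromethane
Product: 3 (S)-3-methyl-3-(nitromethyl)cyclohexan-1-one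
Conditions: MeNO2 (10 equiv), 9-amino-9-deoxy-epi-quinine (5 mol%), PhCO2H (10 mol%), THF, 9 kbar, 50 °C
Reagents that add atoms: none
Why: Asymmetric organocatalytic Michael addition in which the nitronate, a d1 donor whose carbon carries the heteroatom, attacks the β-carbon of the iminium-activated enone (high pressure offsets the β,β-disubstitution), giving a 1,4-related nitro ketone and setting the quaternary C10 centre by catalyst face control.

Step 2
Reactants: 3 (S)-3-methyl-3-(nitromethyl)cyclohexan-1-one; 4 methyl 2-(bromomethyl)prop-2-enoate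
Product: 6 methyl (2S,4aS,8aR)-4a-methyl-4-nitro-8-oxodecahydronaphthalene-2-carboxylate (epimers at the nitro carbon), via nitro acrylate 5 (not isolated)
Conditions: 4 (1.05 equiv), Cs2CO3 (2.2 equiv), DMF, 0 °C to rt, then 50 °C; aq NH4Cl
Reagents that add atoms: none
Why: Proposed new method: the nitronate of 3 is alkylated by the bromomethyl acrylate in an SN2′ (addition–elimination) sense to give 5, whose C5 ketone enolate closes ring B by a reversible 6-endo intramolecular Michael addition, so that C5 and C7 (both α to carbonyls) equilibrate to the trans-fused, equatorial-ester isomer dictated by C10; the closest known type is the α,α′-annulation of enamines or β-keto esters with 2-(bromomethyl)acrylates combined with nitronate SN2′ alkylation.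

Step 3
Reactants: 6 methyl (2S,4aS,8aR)-4a-methyl-4-nitro-8-oxodecahydronaphthalene-2-carboxylate
Product: 7 methyl (2R,4aR,8aR)-4a-methyl-8-oxodecahydronaphthalene-2-carboxylate
Conditions: Bu3SnH (5 equiv), AIBN (0.3 equiv), PhMe, 110 °C
Reagents that add atoms: none
Why: Radical denitration (denitrohydrogenation): Bu3Sn• adds to the nitro group, the adduct fragments to the secondary C9 radical, and this takes H from Bu3SnH, leaving ketone, ester and the three stereocentres untouched.

Step 4
Reactants: 7 methyl (2R,4aR,8aR)-4a-methyl-8-oxodecahydronaphthalene-2-carboxylate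
Product: 8 methyl (2R,4aR,8aS)-4a-methyl-8-methylidenedecahydronaphthalene-2-carboxylate
Conditions: Ph3PCH3Br (2.0 equiv), KOt-Bu (1.9 equiv), THF/PhMe, 0 to 60 °C
Reagents that add atoms: methyltriphenylphosphonium bromide, C[P+](c1ccccc1)(c1ccccc1)c1ccccc1.[Br-]
Why: Wittig methylenation of the ring ketone (the ester is inert to the non-stabilised ylide here), with the basic medium holding C5 and C7 at their thermodynamic trans/equatorial configurations.

Step 5
Reactants: 8 methyl (2R,4aR,8aS)-4a-methyl-8-methylidenedecahydronaphthalene-2-carboxylate; 9 honokiol (3',5-di(prop-2-en-1-yl)-[1,1'-biphenyl]-2,4'-diol)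
Product: 10 methyl (2R,4aR,8R,8aR)-8-{[4'-hydroxy-3',5-di(prop-2-en-1-yl)-[1,1'-biphenyl]-2-yl]oxy}-4a,8-dimethyldecahydronaphthalene-2-carboxylate
Conditions: 9 (3 equiv), TfOH (5 mol%), CH2Cl2, −78 to −40 °C; Et3N quench; chromatography on Et3N-buffered silica
Reagents that add atoms: none
Why: Brønsted acid-catalysed Markovnikov hydroaryloxylation (tert-alkyl aryl ether formation, as in the tert-butylation of phenols with isobutene): protonation of the 1,1-disubstituted alkene gives the tertiary C4 cation, which the phenol oxygen captures from the α (equatorial) face opposite the axial C10 methyl to set C4 (8R), while the monosubstituted allyl groups do not ionise at this temperature and the 2-O ether is separated from the 4'-O regioisomer.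

Step 6
Reactants: 10 methyl (2R,4aR,8R,8aR)-8-{[4'-hydroxy-3',5-di(prop-2-en-1-yl)-[1,1'-biphenyl]-2-yl]oxy}-4a,8-dimethyldecahydronaphthalene-2-carboxylate
Product: 12 2-[(2R,4aR,8R,8aR)-8-{[4'-hydroxy-3',5-di(prop-2-en-1-yl)-[1,1'-biphenyl]-2-yl]oxy}-4a,8-dimethyldecahydronaphthalen-2-yl]propan-2-ol (CNP0219722.1), via methyl ketone 11 (not isolated)
Conditions: MeMgBr (5 equiv), THF, 0 °C to rt; aq NH4Cl
Reagents that add atoms: methylmagnesium bromide, C[Mg]Br
Why: Double Grignard addition to the methyl ester through ketone 11 gives the tertiary carbinol, while the phenol is only deprotonated and the tertiary aryl ether, allyl groups and stereocentres are inert to MeMgBr.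

## Compound list

1 | 3-methylcyclohex-2-en-1-one | CC1=CC(=O)CCC1 | starting material
2 | nitromethane | C[N+](=O)[O-] | starting material
3 | (S)-3-methyl-3-(nitromethyl)cyclohexan-1-one | O=C1CCC[C@](C)(C[N+](=O)[O-])C1 | intermediate
4 | methyl 2-(bromomethyl)prop-2-enoate | C=C(CBr)C(=O)OC | starting material
5 | methyl 2-methylidene-4-[(1S)-1-methyl-3-oxocyclohexyl]-4-nitrobutanoate (epimers at the nitro carbon) | O=C1CCC[C@](C)(C(CC(=C)C(=O)OC)[N+](=O)[O-])C1 | intermediate
6 | methyl (2S,4aS,8aR)-4a-methyl-4-nitro-8-oxodecahydronaphthalene-2-carboxylate (trans-fused, equatorial ester, epimers at the nitro carbon) | O=C1CCC[C@]2(C)C([N+](=O)[O-])C[C@@H](C(=O)OC)C[C@H]21 | intermediate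
7 | methyl (2R,4aR,8aR)-4a-methyl-8-oxodecahydronaphthalene-2-carboxylate | O=C1CCC[C@]2(C)CC[C@@H](C(=O)OC)C[C@H]21 | intermediate
8 | methyl (2R,4aR,8aS)-4a-methyl-8-methylidenedecahydronaphthalene-2-carboxylate | C=C1CCC[C@]2(C)CC[C@@H](C(=O)OC)C[C@H]21 | intermediate
9 | honokiol, 3',5-di(prop-2-en-1-yl)-[1,1'-biphenyl]-2,4'-diol | C=CCc1ccc(O)c(-c2ccc(O)c(CC=C)c2)c1 | starting material
10 | methyl (2R,4aR,8R,8aR)-8-{[4'-hydroxy-3',5-di(prop-2-en-1-yl)-[1,1'-biphenyl]-2-yl]oxy}-4a,8-dimethyldecahydronaphthalene-2-carboxylate | C=CCc1ccc(O[C@]2(C)CCC[C@]3(C)CC[C@@H](C(=O)OC)C[C@H]32)c(-c2ccc(O)c(CC=C)c2)c1 | intermediate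
11 | 1-[(2R,4aR,8R,8aR)-8-{[4'-hydroxy-3',5-di(prop-2-en-1-yl)-[1,1'-biphenyl]-2-yl]oxy}-4a,8-dimethyldecahydronaphthalen-2-yl]ethan-1-one | C=CCc1ccc(O[C@]2(C)CCC[C@]3(C)CC[C@@H](C(C)=O)C[C@H]32)c(-c2ccc(O)c(CC=C)c2)c1 | intermediate
12 | 2-[(2R,4aR,8R,8aR)-8-{[4'-hydroxy-3',5-di(prop-2-en-1-yl)-[1,1'-biphenyl]-2-yl]oxy}-4a,8-dimethyldecahydronaphthalen-2-yl]propan-2-ol | C=CCc1ccc(O[C@]2(C)CCC[C@]3(C)CC[C@@H](C(C)(C)O)C[C@H]32)c(-c2ccc(O)c(CC=C)c2)c1 | target

## Step count and risks

Total step count: 6. Longest linear sequence: 6 steps (1 to 12).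

Steps most likely to fail:

**Step 1** (quaternary centre by asymmetric nitro-Michael addition; needs high pressure and the ee must be confirmed). Fallback, setting out from 1 and 2 and coming back at 3: nitromethane is added to 1 without a chiral catalyst (DBU, neat MeNO2, rt to 60 °C) to give racemic 3-methyl-3-(nitromethyl)cyclohexan-1-one F1. The (S)-enantiomer 3 is then taken from F1 by preparative chiral SFC, so resolution replaces asymmetric catalysis.

**Step 2** (the ketone enolate must form and cyclise in the presence of the more acidic nitro group; oligomerisation through the acrylate is possible). Fallback, setting out from 3 and 4 and coming back at 6: the alkylation is stopped at the SN2′ stage (K2CO3, DMF, 0 °C) and 5 is isolated. Heating 5 with pyrrolidine (PhMe, Dean–Stark, dilute) gives the enamine methyl 2-methylidene-4-[(1S)-1-methyl-3-(pyrrolidin-1-yl)cyclohex-2-en-1-yl]-4-nitrobutanoate F2, which equilibrates with its unproductive double-bond isomer. F2 closes ring B by an intramolecular Stork enamine Michael addition to the bicyclic enamine methyl (2S,4aS,8aR)-4a-methyl-4-nitro-8-(pyrrolidin-1-yl)-1,2,3,4,4a,5,6,8a-octahydronaphthalene-2-carboxylate F3. Aqueous AcOH hydrolysis of F3 returns 6.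

**Step 5** (the 2-OH and 4'-OH of honokiol compete, and the less hindered 4'-O ether may predominate; the ether is acid-labile and the alkene can isomerise or C-alkylate the phenol). Fallback, setting out from 9 and 8 and coming back at 10: 9 is mono-acetylated (Ac2O 1.0 equiv, Et3N, CH2Cl2, −20 °C). The 4'-O-acetate 2'-hydroxy-3,5'-di(prop-2-en-1-yl)-[1,1'-biphenyl]-4-yl acetate F4 is separated from its regioisomer (assigned by HMBC; the rest is saponified back to 9). F4, with only the 2-OH free, is added to 8 under the step 5 conditions to give methyl (2R,4aR,8R,8aR)-8-{[4'-(acetyloxy)-3',5-di(prop-2-en-1-yl)-[1,1'-biphenyl]-2-yl]oxy}-4a,8-dimethyldecahydronaphthalene-2-carboxylate F5. K2CO3 in MeOH then removes the aryl acetate to give 10.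

## Further compounds

F1 | step 1 | rac-3-methyl-3-(nitromethyl)cyclohexan-1-one | O=C1CCCC(C)(C[N+](=O)[O-])C1
F2 | step 2 | methyl 2-methylidene-4-[(1S)-1-methyl-3-(pyrrolidin-1-yl)cyclohex-2-en-1-yl]-4-nitrobutanoate | C1(N2CCCC2)=C[C@@](C)(C(CC(=C)C(=O)OC)[N+](=O)[O-])CCC1
F3 | step 2 | methyl (2S,4aS,8aR)-4a-methyl-4-nitro-8-(pyrrolidin-1-yl)-1,2,3,4,4a,5,6,8a-octahydronaphthalene-2-carboxylate | C1(N2CCCC2)=CCC[C@]2(C)C([N+](=O)[O-])C[C@@H](C(=O)OC)C[C@H]21
F4 | step 5 | 2'-hydroxy-3,5'-di(prop-2-en-1-yl)-[1,1'-biphenyl]-4-yl acetate | C=CCc1ccc(O)c(-c2ccc(OC(C)=O)c(CC=C)c2)c1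
F5 | step 5 | methyl (2R,4aR,8R,8aR)-8-{[4'-(acetyloxy)-3',5-di(prop-2-en-1-yl)-[1,1'-biphenyl]-2-yl]oxy}-4a,8-dimethyldecahydronaphthalene-2-carboxylate | C=CCc1ccc(O[C@]2(C)CCC[C@]3(C)CC[C@@H](C(=O)OC)C[C@H]32)c(-c2ccc(OC(C)=O)c(CC=C)c2)c1
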